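**Plan**

Ring numbering: C1 carries the acrylate, C2 is the ring =CH, C3, C5 and C6 carry CO2H, C4 carries the aryl group, and C6 is bonded to C1.
Cuts, in retrosynthetic order: the side-chain CH=CH next to C1 (Wittig; C1 keeps a CHO), the ring bond C1–C6 (intramolecular Michael), C2–C3 of the opened arm (made as C=C by Horner–Wadsworth–Emmons), C5–C6 (condensation with glyoxylic acid) and C3–C4 (aminocatalytic Michael addition to a cinnamaldehyde).
Enabling feature: with the side chain cut back to CHO, C1 is the α-carbon of a C1=C2 enal that enolises through C3 (dienamine). C6 is the β-carbon of a (Z)-3-formylacrylic acid made of C5, C6 and their two carboxyl carbons (that of C5 at the aldehyde level), stored as a hydroxybutenolide ring.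
Forward order: acyclic C3–C4–C5 chain, then the butenolide (temporary ring), then the carbocycle by C1–C6 together with a cis-fused lactol. The lactol is oxidised to the anhydride, the (R)-3-aryllactate side chain (built from an (R)-glycidate and an aryl Grignard reagent) is joined, and all benzyl groups are removed.
Stereochemistry: C4 from the (S)-diarylprolinol silyl ether catalyst; C6 from C4 during ring closure; C5 and C3 by equilibration (cis-lactol trap, equatorial ester); the lactate centre from potassium (R)-glycidate (chiral pool).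

Key step: step 5

Assumption: 3,3-dimethoxypropanal (9) and potassium (2R)-oxirane-2-carboxylate (14) are taken as purchasable (9 is otherwise one partial hydrolysis away from 1,1,3,3-tetramethoxypropane, 14 is otherwise made from L-serine by bromodeamination and ring closure with KOH); centres and double bonds left undefined in a SMILES are mixtures that are erased later.

**Route**

Step 1
Reactants: 1 3,4-bis(benzyloxy)benzaldehyde; 2 (triphenylphosphoranylidene)acetaldehyde
Product: 3 (2E)-3-[3,4-bis(benzyloxy)phenyl]prop-2-enal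
Conditions: toluene, 80 °C
Reagents that add atoms: none
Why: Wittig olefination with the stabilised formyl ylide should give the (E)-cinnamaldehyde, E being the normal outcome for stabilised ylides.

Step 2
Reactants: 3 (2E)-3-[3,4-bis(benzyloxy)phenyl]prop-2-enal; 4 benzyl (diethoxyphosphoryl)acetate
Product: 5 benzyl (3S)-3-[3,4-bis(benzyloxy)phenyl]-2-(diethoxyphosphoryl)-5-oxopentanoate (both C-2 epimers)
Conditions: (S)-2-{bis[3,5-bis(trifluoromethyl)phenyl][(trimethylsilyl)oxy]methyl}pyrrolidine (10 mol %), PhCO2H (10 mol %), EtOH, rt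
Reagents that add atoms: none
Why: Iminium-catalysed Michael addition of the phosphonoacetate to the enal, in which the (S)-configured silyl ether group shields one face of the s-trans (E)-iminium ion so that the nucleophile adds to the other face and sets C-3 (future ring C4) as (S), while C-2 stays a mixture that step 4 erases.

Step 3
Reactants: 5 benzyl (3S)-3-[3,4-bis(benzyloxy)phenyl]-2-(diethoxyphosphoryl)-5-oxopentanoate; 6 glyoxylic acid monohydrate
Product: 8 benzyl (3R)-3-[3,4-bis(benzyloxy)phenyl]-2-(diethoxyphosphoryl)-3-(2-methoxy-5-oxo-2,5-dihydrofuran-3-yl)propanoate (epimers at C-2 and at the acetal carbon), via hydroxybutenolide 7 (not isolated)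
Conditions: morpholine·HCl, dioxane/H2O, 90 °C; then MeOH, camphor-10-sulfonic acid (cat.), rt
Reagents that add atoms: methanol, CO
Why: Mannich-type aldol condensation of the aldehyde α-CH2 with glyoxylic acid should give the (Z)-3-formylacrylic acid, which closes to the 5-hydroxybutenolide and is then held as its methyl pseudo-ester by acid-catalysed acetalisation; the benzylic centre is untouched (its descriptor changes only through priorities).

Step 4
Reactants: 8 benzyl (3R)-3-[3,4-bis(benzyloxy)phenyl]-2-(diethoxyphosphoryl)-3-(2-methoxy-5-oxo-2,5-dihydrofuran-3-yl)propanoate; 9 3,3-dimethoxypropanal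
Product: 10 benzyl 2-{(R)-[3,4-bis(benzyloxy)phenyl](2-methoxy-5-oxo-2,5-dihydrofuran-3-yl)methyl}-5,5-dimethoxypent-2-enoate (E/Z mixture, acetal epimers)
Conditions: LiN(SiMe3)2, THF, −78 °C; then 9, −78 → 0 °C
Reagents that add atoms: none
Why: Horner–Wadsworth–Emmons olefination of the lithiated phosphonoacetate with the aliphatic aldehyde builds the future C2=C3 unit and removes the C-2 stereocentre, the E/Z ratio being irrelevant because both isomers pass through the same dienamine in step 5.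

Step 5
Reactants: 10 benzyl 2-{(R)-[3,4-bis(benzyloxy)phenyl](2-methoxy-5-oxo-2,5-dihydrofuran-3-yl)methyl}-5,5-dimethoxypent-2-enoate
Product: 12 benzyl (3aR,4R,5R,7aR)-4-[3,4-bis(benzyloxy)phenyl]-7-formyl-3-hydroxy-1-oxo-1,3,3a,4,5,7a-hexahydro-2-benzofuran-5-carboxylate (both lactol epimers), via formyl hydroxybutenolide 11 (not isolated)
Conditions: 2 M aq HCl, THF, 40 °C; then pyrrolidine (30 mol %), AcOH (30 mol %), CH2Cl2, rt
Reagents that add atoms: water, O
Why: Aqueous acid unmasks both latent carbonyl groups to give 11; pyrrolidine then turns the CH2–CHO end of the pentenoate arm into a dienamine whose α-carbon (future ring C1) is nucleophilic, and turns the ring-opened hydroxybutenolide into the iminium ion of a (Z)-3-formylacrylic acid whose β-carbon (future C6) is attacked intramolecularly, after which hydrolysis, shift of the double bond into conjugation with the C1 formyl group and re-closure of the hemiacylal should give 12. The closest known reaction type is the amine-catalysed intramolecular Michael (Rauhut–Currier-type) cyclisation of enals through dienamines. The carbocycle closes 6-endo-trig at the acceptor C5=C6, and the lactol ring re-forms by 5-exo-trig attack of the C6 carboxyl on the C5 formyl group. C6 is controlled by C4 (allylic 1,2-strain with the C5 formyl/iminium group keeps the C4–H in the plane of the (Z)-acceptor, so C1 should add anti to the aryl group and the C6 carboxyl end trans to it), C5 (α to the aldehyde) epimerises through its enamine and is held by the lactol that only the cis C5/C6 isomer can form, and C3 (α to the ester, γ to the enal) equilibrates through the dienamine to the equatorial ester trans to the aryl group. The step needs 1,4- and not 1,2-addition and attack at C6 and not at C5; the soft, ester-stabilised dienamine with iminium activation should secure the first and the fully substituted C5 the second, and because the C2=C3 geometry and the C3 and acetal centres of 10 are all erased on the way, every isomer of 10 converges on 12.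

Step 6
Reactants: 12 benzyl (3aR,4R,5R,7aR)-4-[3,4-bis(benzyloxy)phenyl]-7-formyl-3-hydroxy-1-oxo-1,3,3a,4,5,7a-hexahydro-2-benzofuran-5-carboxylate
Product: 13 benzyl (3aR,4S,5R,7aR)-4-[3,4-bis(benzyloxy)phenyl]-7-formyl-1,3-dioxo-1,3,3a,4,5,7a-hexahydro-2-benzofuran-5-carboxylate
Conditions: PhI(OAc)2, TEMPO (10 mol %), CH2Cl2, rt
Reagents that add atoms: none
Why: Oxoammonium (TEMPO) oxidation of the lactol OH should give the cis-fused cyclic anhydride, bringing the C5 carboxyl carbon to its final oxidation level without touching the enal or any stereocentre (the C4 descriptor changes only through priorities).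

Step 7
Reactants: 14 potassium (2R)-oxirane-2-carboxylate; 15 benzyl bromide
Product: 16 benzyl (2R)-oxirane-2-carboxylate
Conditions: BnEt3NCl (10 mol %), CH2Cl2, 40 °C
Reagents that add atoms: none
Why: SN2 O-alkylation of the carboxylate by benzyl bromide under phase-transfer catalysis (Williamson-type ester formation), in which neither the epoxide nor the (R) centre takes part.

Step 8
Reactants: 17 1,2-bis(benzyloxy)-4-bromobenzene; 18 magnesium; 16 benzyl (2R)-oxirane-2-carboxylate
Product: 20 benzyl (2R)-3-[3,4-bis(benzyloxy)phenyl]-2-hydroxypropanoate, via arylmagnesium bromide 19 (not isolated)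
Conditions: Mg turnings, I2 (cat.), THF, 50 °C; then slow addition to 16, CuI (10 mol %), THF, −40 → −20 °C; sat. aq NH4Cl
Reagents that add atoms: none
Why: Copper-catalysed SN2 opening of the glycidic ester by the aryl Grignard reagent at the unsubstituted C-3 should outrun addition to the ester at low temperature with inverse addition, and because the C-2–O bond is not broken the (R) centre of 16 is carried over unchanged.

Step 9
Reactants: 20 benzyl (2R)-3-[3,4-bis(benzyloxy)phenyl]-2-hydroxypropanoate; 21 bromoacetyl bromide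
Product: 22 benzyl (2R)-3-[3,4-bis(benzyloxy)phenyl]-2-[(bromoacetyl)oxy]propanoate
Conditions: pyridine, CH2Cl2, 0 °C
Reagents that add atoms: none
Why: O-acylation of the secondary alcohol by the acid bromide (nucleophilic acyl substitution), with retention at the carbinol carbon.

Step 10
Reactants: 22 benzyl (2R)-3-[3,4-bis(benzyloxy)phenyl]-2-[(bromoacetyl)oxy]propanoate; 23 triphenylphosphane
Product: 25 benzyl (2R)-3-[3,4-bis(benzyloxy)phenyl]-2-{[(triphenylphosphoranylidene)acetyl]oxy}propanoate, via phosphonium bromide 24 (not isolated)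
Conditions: toluene, rt; then aq Na2CO3, CH2Cl2, 0 °C
Reagents that add atoms: none
Why: SN2 quaternisation of PPh3 by the α-bromo ester and deprotonation of the salt should give the stabilised Wittig ylide, the mild base leaving the α-acyloxy ester centre intact.

Step 11
Reactants: 13 benzyl (3aR,4S,5R,7aR)-4-[3,4-bis(benzyloxy)phenyl]-7-formyl-1,3-dioxo-1,3,3a,4,5,7a-hexahydro-2-benzofuran-5-carboxylate; 25 benzyl (2R)-3-[3,4-bis(benzyloxy)phenyl]-2-{[(triphenylphosphoranylidene)acetyl]oxy}propanoate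
Product: 26 benzyl (3aR,4S,5R,7aR)-4-[3,4-bis(benzyloxy)phenyl]-7-[(1E)-3-({(2R)-1-(benzyloxy)-3-[3,4-bis(benzyloxy)phenyl]-1-oxopropan-2-yl}oxy)-3-oxoprop-1-en-1-yl]-1,3-dioxo-1,3,3a,4,5,7a-hexahydro-2-benzofuran-5-carboxylate
Conditions: CH2Cl2, rt
Reagents that add atoms: none
Why: Wittig olefination of the enal with the stabilised ylide should give the (E)-dienoate and join the two fragments, the anhydride being far less reactive toward the ylide at room temperature and the non-basic medium preserving C3 and C6.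

Step 12
Reactants: 26 benzyl (3aR,4S,5R,7aR)-4-[3,4-bis(benzyloxy)phenyl]-7-[(1E)-3-({(2R)-1-(benzyloxy)-3-[3,4-bis(benzyloxy)phenyl]-1-oxopropan-2-yl}oxy)-3-oxoprop-1-en-1-yl]-1,3-dioxo-1,3,3a,4,5,7a-hexahydro-2-benzofuran-5-carboxylate
Product: 27 (1R,2R,3S,4R)-6-[(1E)-3-{[(1R)-1-carboxy-2-(3,4-dihydroxyphenyl)ethyl]oxy}-3-oxoprop-1-en-1-yl]-3-(3,4-dihydroxyphenyl)cyclohex-5-ene-1,2,4-tricarboxylic acid
Conditions: BCl3, C6HMe5, CH2Cl2, −78 → 0 °C; then H2O, THF, rt
Reagents that add atoms: water, O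
Why: Lewis-acid debenzylation with a cation scavenger should remove the four aryl benzyl ethers at low temperature and the two benzyl esters on warming, without base or hydrogen, so the diene and the enolisable ring centres survive, and water opens the anhydride to the cis-diacid.

**Compound list**

1 | 3,4-bis(benzyloxy)benzaldehyde | O=Cc1ccc(OCc2ccccc2)c(OCc2ccccc2)c1 | starting material
2 | (triphenylphosphoranylidene)acetaldehyde | O=CC=P(c1ccccc1)(c1ccccc1)c1ccccc1 | starting material
3 | (2E)-3-[3,4-bis(benzyloxy)phenyl]prop-2-enal | O=C/C=C/c1ccc(OCc2ccccc2)c(OCc2ccccc2)c1 | intermediate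
4 | benzyl (diethoxyphosphoryl)acetate | CCOP(=O)(CC(=O)OCc1ccccc1)OCC | starting material
5 | benzyl (3S)-3-[3,4-bis(benzyloxy)phenyl]-2-(diethoxyphosphoryl)-5-oxopentanoate | O=CC[C@@H](c1ccc(OCc2ccccc2)c(OCc2ccccc2)c1)C(P(=O)(OCC)OCC)C(=O)OCc1ccccc1 | intermediate
6 | glyoxylic acid monohydrate (2,2-dihydroxyacetic acid) | OC(O)C(=O)O | starting material
7 | benzyl (3R)-3-[3,4-bis(benzyloxy)phenyl]-2-(diethoxyphosphoryl)-3-(2-hydroxy-5-oxo-2,5-dihydrofuran-3-yl)propanoate | OC1OC(=O)C=C1[C@@H](c1ccc(OCc2ccccc2)c(OCc2ccccc2)c1)C(P(=O)(OCC)OCC)C(=O)OCc1ccccc1 | intermediate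
8 | benzyl (3R)-3-[3,4-bis(benzyloxy)phenyl]-2-(diethoxyphosphoryl)-3-(2-methoxy-5-oxo-2,5-dihydrofuran-3-yl)propanoate | COC1OC(=O)C=C1[C@@H](c1ccc(OCc2ccccc2)c(OCc2ccccc2)c1)C(P(=O)(OCC)OCC)C(=O)OCc1ccccc1 | intermediate
9 | 3,3-dimethoxypropanal | COC(CC=O)OC | starting material
10 | benzyl 2-{(R)-[3,4-bis(benzyloxy)phenyl](2-methoxy-5-oxo-2,5-dihydrofuran-3-yl)methyl}-5,5-dimethoxypent-2-enoate | COC(OC)CC=C(C(=O)OCc1ccccc1)[C@H](c1ccc(OCc2ccccc2)c(OCc2ccccc2)c1)C1=CC(=O)OC1OC | intermediate
11 | benzyl 2-{(R)-[3,4-bis(benzyloxy)phenyl](2-hydroxy-5-oxo-2,5-dihydrofuran-3-yl)methyl}-5-oxopent-2-enoate | O=CCC=C(C(=O)OCc1ccccc1)[C@H](c1ccc(OCc2ccccc2)c(OCc2ccccc2)c1)C1=CC(=O)OC1O | intermediate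
12 | benzyl (3aR,4R,5R,7aR)-4-[3,4-bis(benzyloxy)phenyl]-7-formyl-3-hydroxy-1-oxo-1,3,3a,4,5,7a-hexahydro-2-benzofuran-5-carboxylate | O=CC1=C[C@@H](C(=O)OCc3ccccc3)[C@H](c3ccc(OCc4ccccc4)c(OCc4ccccc4)c3)[C@H]2C(O)OC(=O)[C@@H]12 | intermediate
13 | benzyl (3aR,4S,5R,7aR)-4-[3,4-bis(benzyloxy)phenyl]-7-formyl-1,3-dioxo-1,3,3a,4,5,7a-hexahydro-2-benzofuran-5-carboxylate | O=CC1=C[C@@H](C(=O)OCc3ccccc3)[C@H](c3ccc(OCc4ccccc4)c(OCc4ccccc4)c3)[C@H]2C(=O)OC(=O)[C@@H]12 | intermediate
14 | potassium (2R)-oxirane-2-carboxylate | [K+].[O-]C(=O)[C@H]1CO1 | starting material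
15 | benzyl bromide | BrCc1ccccc1 | starting material
16 | benzyl (2R)-oxirane-2-carboxylate | O=C(OCc1ccccc1)[C@H]1CO1 | intermediate
17 | 1,2-bis(benzyloxy)-4-bromobenzene | Brc1ccc(OCc2ccccc2)c(OCc2ccccc2)c1 | starting material
18 | magnesium | [Mg] | starting material
19 | [3,4-bis(benzyloxy)phenyl]magnesium bromide | Br[Mg]c1ccc(OCc2ccccc2)c(OCc2ccccc2)c1 | intermediate
20 | benzyl (2R)-3-[3,4-bis(benzyloxy)phenyl]-2-hydroxypropanoate | O[C@H](Cc1ccc(OCc2ccccc2)c(OCc2ccccc2)c1)C(=O)OCc1ccccc1 | intermediate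
21 | bromoacetyl bromide | BrCC(Br)=O | starting material
22 | benzyl (2R)-3-[3,4-bis(benzyloxy)phenyl]-2-[(bromoacetyl)oxy]propanoate | BrCC(=O)O[C@H](Cc1ccc(OCc2ccccc2)c(OCc2ccccc2)c1)C(=O)OCc1ccccc1 | intermediate
23 | triphenylphosphane | c1ccc(cc1)P(c1ccccc1)c1ccccc1 | starting material
24 | [2-({(2R)-1-(benzyloxy)-3-[3,4-bis(benzyloxy)phenyl]-1-oxopropan-2-yl}oxy)-2-oxoethyl](triphenyl)phosphonium bromide | [Br-].O=C(C[P+](c1ccccc1)(c1ccccc1)c1ccccc1)O[C@H](Cc1ccc(OCc2ccccc2)c(OCc2ccccc2)c1)C(=O)OCc1ccccc1 | intermediate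
25 | benzyl (2R)-3-[3,4-bis(benzyloxy)phenyl]-2-{[(triphenylphosphoranylidene)acetyl]oxy}propanoate | O=C(C=P(c1ccccc1)(c1ccccc1)c1ccccc1)O[C@H](Cc1ccc(OCc2ccccc2)c(OCc2ccccc2)c1)C(=O)OCc1ccccc1 | intermediate
26 | benzyl (3aR,4S,5R,7aR)-4-[3,4-bis(benzyloxy)phenyl]-7-[(1E)-3-({(2R)-1-(benzyloxy)-3-[3,4-bis(benzyloxy)phenyl]-1-oxopropan-2-yl}oxy)-3-oxoprop-1-en-1-yl]-1,3-dioxo-1,3,3a,4,5,7a-hexahydro-2-benzofuran-5-carboxylate | O=C(/C=C/C1=C[C@@H](C(=O)OCc3ccccc3)[C@H](c3ccc(OCc4ccccc4)c(OCc4ccccc4)c3)[C@H]2C(=O)OC(=O)[C@@H]12)O[C@H](Cc1ccc(OCc2ccccc2)c(OCc2ccccc2)c1)C(=O)OCc1ccccc1 | intermediate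
27 | (1R,2R,3S,4R)-6-[(1E)-3-{[(1R)-1-carboxy-2-(3,4-dihydroxyphenyl)ethyl]oxy}-3-oxoprop-1-en-1-yl]-3-(3,4-dihydroxyphenyl)cyclohex-5-ene-1,2,4-tricarboxylic acid | O=C(/C=C/C1=C[C@@H](C(=O)O)[C@H](c2ccc(O)c(O)c2)[C@@H](C(=O)O)[C@H]1C(=O)O)O[C@H](Cc1ccc(O)c(O)c1)C(=O)O | target

**Count and risks**

Total: 12 steps. Longest linear sequence: 8 steps (steps 1, 2, 3, 4, 5, 6, 11, 12).

Most likely to fail:

1. Step 5. The dienamine may add 1,2 to the C5 formyl/iminium carbon and condense (aldol) instead of adding 1,4. C1 may add to the aryl-bearing face of C6. Equilibration at C3 may stop short or favour the trans ester only weakly. The fallback sets out from 10 and comes back at 13. Acid hydrolysis of 10 as in step 5 gives 11, which is oxidised with Dess–Martin periodinane to the maleic anhydride aldehyde benzyl 2-{[3,4-bis(benzyloxy)phenyl](2,5-dioxo-2,5-dihydrofuran-3-yl)methyl}-5-oxopent-2-enoate F1 (benzylic configuration as in 10). t-BuMe2SiOTf/Et3N then gives the silyl dienol ether benzyl 2-{[3,4-bis(benzyloxy)phenyl](2,5-dioxo-2,5-dihydrofuran-3-yl)methyl}-5-[(tert-butyldimethylsilyl)oxy]penta-2,4-dienoate F2. An intramolecular Mukaiyama–Michael addition (Me3SiOTf cat., CH2Cl2, −78 °C) of its α-carbon to the unsubstituted anhydride carbon, aqueous work-up and a trace of Et3N to move the double bond into conjugation should give 13. This removes the aldehyde that invites 1,2-addition, keeps the acceptor (Z) inside the anhydride ring, and lets the ring fusion be set by protonation on the convex face.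

2. Step 4. Aldehyde 9 may lose methanol under base, the butenolide may be deprotonated at its γ-positions with epimerisation at the benzylic carbon, and the α-branched phosphonate may olefinate slowly. The fallback sets out from 8 and comes back at 10. Olefination of 8 with aqueous formaldehyde and K2CO3 gives the α-methylene ester benzyl 2-{(R)-[3,4-bis(benzyloxy)phenyl](2-methoxy-5-oxo-2,5-dihydrofuran-3-yl)methyl}prop-2-enoate F3. Olefin cross-metathesis of F3 with 4,4-dimethoxybut-1-ene (second-generation Hoveyda–Grubbs catalyst, CH2Cl2, 40 °C) should then give 10 without a strong base and without the β-alkoxy aldehyde.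

3. Step 11. The ylide may be acylated by the anhydride, or may act as a base and move the ring double bond out of the C1=C2 position. The fallback sets out from 12 and comes back at 27. MeOH with camphor-10-sulfonic acid converts 12 into the methyl pseudo-ester benzyl (3aR,4R,5R,7aR)-4-[3,4-bis(benzyloxy)phenyl]-7-formyl-3-methoxy-1-oxo-1,3,3a,4,5,7a-hexahydro-2-benzofuran-5-carboxylate F4. Wittig reaction with 25 gives the dienoate benzyl (3aR,4R,5R,7aR)-4-[3,4-bis(benzyloxy)phenyl]-7-[(1E)-3-({(2R)-1-(benzyloxy)-3-[3,4-bis(benzyloxy)phenyl]-1-oxopropan-2-yl}oxy)-3-oxoprop-1-en-1-yl]-3-methoxy-1-oxo-1,3,3a,4,5,7a-hexahydro-2-benzofuran-5-carboxylate F5. Aqueous acid followed by Pinnick oxidation (NaClO2, NaH2PO4, 2-methylbut-2-ene, t-BuOH/H2O) gives the diacid (1R,2R,5R,6R)-5-[(benzyloxy)carbonyl]-6-[3,4-bis(benzyloxy)phenyl]-3-[(1E)-3-({(2R)-1-(benzyloxy)-3-[3,4-bis(benzyloxy)phenyl]-1-oxopropan-2-yl}oxy)-3-oxoprop-1-en-1-yl]cyclohex-3-ene-1,2-dicarboxylic acid F6. F6 is debenzylated under the conditions of step 12 to 27.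

Further compounds
F1 | step 5 | benzyl 2-{[3,4-bis(benzyloxy)phenyl](2,5-dioxo-2,5-dihydrofuran-3-yl)methyl}-5-oxopent-2-enoate (benzylic configuration as in 10) | O=CCC=C(C(=O)OCc1ccccc1)[C@H](c1ccc(OCc2ccccc2)c(OCc2ccccc2)c1)C1=CC(=O)OC1=O
F2 | step 5 | benzyl 2-{[3,4-bis(benzyloxy)phenyl](2,5-dioxo-2,5-dihydrofuran-3-yl)methyl}-5-[(tert-butyldimethylsilyl)oxy]penta-2,4-dienoate (benzylic configuration as in 10) | CC(C)(C)[Si](C)(C)OC=CC=C(C(=O)OCc1ccccc1)[C@H](c1ccc(OCc2ccccc2)c(OCc2ccccc2)c1)C1=CC(=O)OC1=O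
F3 | step 4 | benzyl 2-{(R)-[3,4-bis(benzyloxy)phenyl](2-methoxy-5-oxo-2,5-dihydrofuran-3-yl)methyl}prop-2-enoate | C=C(C(=O)OCc1ccccc1)[C@H](c1ccc(OCc2ccccc2)c(OCc2ccccc2)c1)C1=CC(=O)OC1OC
F4 | step 11 | benzyl (3aR,4R,5R,7aR)-4-[3,4-bis(benzyloxy)phenyl]-7-formyl-3-methoxy-1-oxo-1,3,3a,4,5,7a-hexahydro-2-benzofuran-5-carboxylate | O=CC1=C[C@@H](C(=O)OCc3ccccc3)[C@H](c3ccc(OCc4ccccc4)c(OCc4ccccc4)c3)[C@H]2C(OC)OC(=O)[C@@H]12
F5 | step 11 | benzyl (3aR,4R,5R,7aR)-4-[3,4-bis(benzyloxy)phenyl]-7-[(1E)-3-({(2R)-1-(benzyloxy)-3-[3,4-bis(benzyloxy)phenyl]-1-oxopropan-2-yl}oxy)-3-oxoprop-1-en-1-yl]-3-methoxy-1-oxo-1,3,3a,4,5,7a-hexahydro-2-benzofuran-5-carboxylate | O=C(/C=C/C1=C[C@@H](C(=O)OCc3ccccc3)[C@H](c3ccc(OCc4ccccc4)c(OCc4ccccc4)c3)[C@H]2C(OC)OC(=O)[C@@H]12)O[C@H](Cc1ccc(OCc2ccccc2)c(OCc2ccccc2)c1)C(=O)OCc1ccccc1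
F6 | step 11 | (1R,2R,5R,6R)-5-[(benzyloxy)carbonyl]-6-[3,4-bis(benzyloxy)phenyl]-3-[(1E)-3-({(2R)-1-(benzyloxy)-3-[3,4-bis(benzyloxy)phenyl]-1-oxopropan-2-yl}oxy)-3-oxoprop-1-en-1-yl]cyclohex-3-ene-1,2-dicarboxylic acid | O=C(/C=C/C1=C[C@@H](C(=O)OCc3ccccc3)[C@H](c3ccc(OCc4ccccc4)c(OCc4ccccc4)c3)[C@@H](C(=O)O)[C@H]1C(=O)O)O[C@H](Cc1ccc(OCc2ccccc2)c(OCc2ccccc2)c1)C(=O)OCc1ccccc1
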